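**Retrosynthetic overview**
1. The target comes from C-4 epimerisation and desilylation of the cis keto alcohol formed when an aryllithium opens an aryl-substituted, cis-fused furo[3,4-c]furanone (ketone C–C bond).
2. That lactone comes from a nickel/decatungstate C(sp3)–H arylation of the unsubstituted bicyclic lactone with the same aryl bromide (C-2–aryl bond, C-2 set on the convex face).
3. The bicyclic lactone comes from desymmetrising monoreduction of a meso N-phenyl imide, then borohydride reduction and lactonisation; the imide comes from a [3+2] cycloaddition of N-phenylmaleimide with the parent carbonyl ylide.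
4. The aryl bromide (used twice) comes from anisole by 2,4-dibromination, ortho-selective Br/Li exchange–borylation–oxidation and silylation.
5. Ring order: oxolane ring first (cycloaddition), then the imide ring is converted into the lactone ring, which is opened at the end.

Assumption: where a chiral catalyst or ligand is named, that enantiomer is taken to give the configuration drawn (if its sense of induction proves opposite, the mirror image is used), and 8 is prepared because it is not a stock chemical.

**Route**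

Step 1
Reactants: 1 anisole
Product: 2 2,4-dibromo-1-methoxybenzene
Conditions: Br2 (2.1 equiv), AcOH, rt
Reagents that add atoms: bromine, BrBr
Why: Electrophilic aromatic bromination, in which the methoxy group directs the first bromine para and the second ortho.

Step 2
Reactants: 2 2,4-dibromo-1-methoxybenzene
Product: 5 5-bromo-2-methoxyphenol, via aryllithium 3 (not isolated), via arylborate 4 (not isolated)
Conditions: n-BuLi (1.0 equiv), Et2O, −78 °C; B(OMe)3, −78 °C to rt; then AcOH, 30% H2O2, 0 °C to rt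
Reagents that add atoms: hydrogen peroxide, OO
Why: Bromine–lithium exchange is selective for the bromine ortho to the coordinating methoxy group, and borylation followed by oxidative C–B to C–O migration gives the phenol with bromine para to OMe (halogen–metal exchange, borylation–oxidation).

Step 3
Reactants: 5 5-bromo-2-methoxyphenol
Product: 6 (5-bromo-2-methoxyphenoxy)tri(propan-2-yl)silane
Conditions: TIPSCl, imidazole, DMF, rt
Reagents that add atoms: chlorotri(propan-2-yl)silane, CC(C)[Si](Cl)(C(C)C)C(C)C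
Why: Phenol silylation, chosen because the TIPS ether has no weak hydridic C–H, survives base and organolithiums, and is removed by fluoride at the end.

Step 4
Reactants: 7 (trimethylsilyl)methanol
Product: 8 [(chloromethoxy)methyl]trimethylsilane
Conditions: (CH2O)n, HCl (g), 0 °C; CaCl2, distil
Reagents that add atoms: formaldehyde (as paraformaldehyde), C=O; hydrogen chloride, Cl
Why: Chloromethylation of an alcohol (hemiformal to α-chloro ether), as used for other chloromethyl ethers.

Step 5
Reactants: 9 maleic anhydride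
Product: 11 N-phenylmaleimide, via maleanilic acid 10 (not isolated)
Conditions: PhNH2, Et2O, rt; then Ac2O, NaOAc, 100 °C
Reagents that add atoms: aniline, Nc1ccccc1
Why: Anhydride aminolysis followed by cyclodehydration (imide formation); the N-phenyl group suits both the cycloaddition and the later desymmetrisation.

Step 6
Reactants: 11 N-phenylmaleimide; 8 [(chloromethoxy)methyl]trimethylsilane
Product: 13 (3aR,6aS)-5-phenyltetrahydro-1H-furo[3,4-c]pyrrole-4,6(5H)-dione, via carbonyl ylide 12 (not isolated)
Conditions: CsF, MeCN, rt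
Reagents that add atoms: none
Why: Fluoride-triggered 1,3-elimination gives the parent carbonyl ylide, whose concerted suprafacial 1,3-dipolar cycloaddition to the cis alkene forms the oxolane ring as the cis-fused meso imide only.

Step 7
Reactants: 13 (3aR,6aS)-5-phenyltetrahydro-1H-furo[3,4-c]pyrrole-4,6(5H)-dione
Product: 14 (3aR,6aS)-6-hydroxy-5-phenylhexahydro-4H-furo[3,4-c]pyrrol-4-one
Conditions: (3aS,8aR)-2-methoxy-3,3a,8,8a-tetrahydro-2H-indeno[1,2-d][1,3,2]oxazaborole (10 mol%), BH3·THF, THF, 0 °C to rt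
Reagents that add atoms: none
Why: Oxazaborolidine-catalysed enantioselective borane monoreduction of a meso imide (desymmetrisation), in which the catalyst selects one of the two enantiotopic carbonyls and so fixes the absolute configuration of both ring-fusion carbons (the new hemiaminal centre is lost in step 8).

Step 8
Reactants: 14 (3aR,6aS)-6-hydroxy-5-phenylhexahydro-4H-furo[3,4-c]pyrrol-4-one
Product: 16 (3aS,6aR)-tetrahydro-1H,3H-furo[3,4-c]furan-1-one, via hydroxy anilide 15 (not isolated)
Conditions: NaBH4, EtOH, 0 °C to rt; then 2 M H2SO4, 60 °C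
Reagents that add atoms: none
Why: Borohydride reduces the ring-opened aldehyde tautomer of the hydroxylactam, and acid-catalysed lactonisation of the cis γ-hydroxy anilide expels aniline with the cis ring fusion retained (reductive ring opening, intramolecular acyl transfer).

Step 9
Reactants: 16 (3aS,6aR)-tetrahydro-1H,3H-furo[3,4-c]furan-1-one (3 equiv, excess recovered); 6 (5-bromo-2-methoxyphenoxy)tri(propan-2-yl)silane
Product: 17 (3aR,4S,6aR)-4-{4-methoxy-3-[(triisopropylsilyl)oxy]phenyl}tetrahydro-1H,3H-furo[3,4-c]furan-1-one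
Conditions: (n-Bu4N)4[W10O32] (2 mol%), NiBr2(MeOCH2CH2OMe) (10 mol%), 4,4′-di-tert-butyl-2,2′-bipyridine (10 mol%), K3PO4, MeCN, 390 nm LEDs, rt
Reagents that add atoms: none
Why: Proposed new method: photoexcited decatungstate, an electrophilic hydrogen-atom abstractor, should take the most hydridic ether C–H, namely the ring CH2 next to the ring-fusion carbon that carries the acyloxymethyl arm, rather than the CH2 next to the carbonyl-bearing carbon (inductively deactivated), the lactone OCH2 (acyloxy-deactivated) or the α-C–H; the α-oxy radical is then captured on the convex face of the cis-fused bicycle by the aryl nickel bromide (divalent nickel) formed from 6 and zerovalent nickel, and reductive elimination from trivalent nickel forms the C-2–aryl bond trans to the lactone CH2, setting C-2 as S; the closest known reaction type is decatungstate/nickel dual-catalysed C(sp3)–H arylation of simple cyclic ethers with aryl bromides, which has not been shown to discriminate two unlike ether methylenes of a bicyclic lactone or to set a stereocentre this way.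

Step 10
Reactants: 17 (3aR,4S,6aR)-4-{4-methoxy-3-[(triisopropylsilyl)oxy]phenyl}tetrahydro-1H,3H-furo[3,4-c]furan-1-one; 6 (5-bromo-2-methoxyphenoxy)tri(propan-2-yl)silane
Product: 19 [(3R,4R,5S)-4-(hydroxymethyl)-5-{4-methoxy-3-[(triisopropylsilyl)oxy]phenyl}oxolan-3-yl]{4-methoxy-3-[(triisopropylsilyl)oxy]phenyl}methanone, via aryllithium 18 (not isolated)
Conditions: 6, n-BuLi, THF, −78 °C; then 17, −78 °C; AcOH
Reagents that add atoms: none
Why: Halogen–lithium exchange and nucleophilic acyl addition to the γ-lactone, where the lithium hemiketal alkoxide is stable at −78 °C and prevents a second addition; the cis keto alcohol (in equilibrium with its bicyclic lactol) is released on quench with no stereocentre touched.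

Step 11
Reactants: 19 [(3R,4R,5S)-4-(hydroxymethyl)-5-{4-methoxy-3-[(triisopropylsilyl)oxy]phenyl}oxolan-3-yl]{4-methoxy-3-[(triisopropylsilyl)oxy]phenyl}methanone
Product: 21 [(3S,4R,5S)-4-(hydroxymethyl)-5-(3-hydroxy-4-methoxyphenyl)oxolan-3-yl](3-hydroxy-4-methoxyphenyl)methanone, via trans ketone 20 (not isolated)
Conditions: 1,8-diazabicyclo[5.4.0]undec-7-ene (0.3 equiv), toluene, 50 °C; then n-Bu4NF, AcOH, THF, 0 °C to rt
Reagents that add atoms: none
Why: Base-mediated epimerisation through the ketone enolate moves the aroyl group to the thermodynamically favoured position trans to the C-3 arm (all-trans, C-4 becomes S), and buffered fluoride then cleaves both aryl silyl ethers (enolisation–epimerisation, desilylation).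

**Compound list**
1 | anisole | COc1ccccc1 | starting material
2 | 2,4-dibromo-1-methoxybenzene | COc1ccc(Br)cc1Br | intermediate
3 | (5-bromo-2-methoxyphenyl)lithium | [Li]c1cc(Br)ccc1OC | intermediate
4 | lithium (5-bromo-2-methoxyphenyl)trimethoxyborate | [Li+].CO[B-](OC)(OC)c1cc(Br)ccc1OC | intermediate
5 | 5-bromo-2-methoxyphenol | COc1ccc(Br)cc1O | intermediate
6 | (5-bromo-2-methoxyphenoxy)tri(propan-2-yl)silane | COc1ccc(Br)cc1O[Si](C(C)C)(C(C)C)C(C)C | intermediate
7 | (trimethylsilyl)methanol | C[Si](C)(C)CO | starting material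
8 | [(chloromethoxy)methyl]trimethylsilane | C[Si](C)(C)COCCl | intermediate
9 | maleic anhydride | O=C1C=CC(=O)O1 | starting material
10 | (Z)-4-anilino-4-oxobut-2-enoic acid (maleanilic acid) | OC(=O)/C=C\C(=O)Nc1ccccc1 | intermediate
11 | N-phenylmaleimide | O=C1C=CC(=O)N1c1ccccc1 | intermediate
12 | formaldehyde O-methylide (parent carbonyl ylide) | C=[O+][CH2-] | intermediate
13 | (3aR,6aS)-5-phenyltetrahydro-1H-furo[3,4-c]pyrrole-4,6(5H)-dione (cis-fused, meso) | O=C1N(c3ccccc3)C(=O)[C@H]2COC[C@@H]12 | intermediate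
14 | (3aR,6aS)-6-hydroxy-5-phenylhexahydro-4H-furo[3,4-c]pyrrol-4-one (cis-fused; C-6 epimers, centre lost in step 8) | OC1N(c3ccccc3)C(=O)[C@H]2COC[C@@H]12 | intermediate
15 | (3R,4R)-4-(hydroxymethyl)-N-phenyloxolane-3-carboxamide (cis) | OC[C@@H]1COC[C@@H]1C(=O)Nc2ccccc2 | intermediate
16 | (3aS,6aR)-tetrahydro-1H,3H-furo[3,4-c]furan-1-one (cis-fused) | O=C1OC[C@H]2[C@@H]1COC2 | intermediate
17 | (3aR,4S,6aR)-4-{4-methoxy-3-[(triisopropylsilyl)oxy]phenyl}tetrahydro-1H,3H-furo[3,4-c]furan-1-one (aryl on the convex face) | O=C1OC[C@H]2[C@@H]1CO[C@@H]2c3ccc(OC)c(O[Si](C(C)C)(C(C)C)C(C)C)c3 | intermediate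
18 | {4-methoxy-3-[(triisopropylsilyl)oxy]phenyl}lithium | [Li]c1ccc(OC)c(O[Si](C(C)C)(C(C)C)C(C)C)c1 | intermediate
19 | [(3R,4R,5S)-4-(hydroxymethyl)-5-{4-methoxy-3-[(triisopropylsilyl)oxy]phenyl}oxolan-3-yl]{4-methoxy-3-[(triisopropylsilyl)oxy]phenyl}methanone (aroyl cis to CH2OH) | COc1ccc(C(=O)[C@H]2CO[C@H](c3ccc(OC)c(O[Si](C(C)C)(C(C)C)C(C)C)c3)[C@H]2CO)cc1O[Si](C(C)C)(C(C)C)C(C)C | intermediate
20 | [(3S,4R,5S)-4-(hydroxymethyl)-5-{4-methoxy-3-[(triisopropylsilyl)oxy]phenyl}oxolan-3-yl]{4-methoxy-3-[(triisopropylsilyl)oxy]phenyl}methanone (all-trans) | COc1ccc(C(=O)[C@@H]2CO[C@H](c3ccc(OC)c(O[Si](C(C)C)(C(C)C)C(C)C)c3)[C@H]2CO)cc1O[Si](C(C)C)(C(C)C)C(C)C | intermediate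
21 | [(3S,4R,5S)-4-(hydroxymethyl)-5-(3-hydroxy-4-methoxyphenyl)oxolan-3-yl](3-hydroxy-4-methoxyphenyl)methanone | COc1ccc(C(=O)[C@@H]2CO[C@H](c3ccc(OC)c(O)c3)[C@H]2CO)cc1O | target

**Step count and convergence**
Total step count: 11. Longest linear sequence: 7 steps (steps 5, 6, 7, 8, 9, 10, 11; equally steps 4, 6–11). The aryl branch (steps 1–3) feeds both step 9 and step 10.

**Three steps most likely to fail**

Step 9 (the new reaction). The arylation may go to the other ether CH2, or the electron-rich bromide may quench the excited decatungstate. The fallback uses known chemistry, sets out from 6 and comes back at 21. Compound 6 is lithiated (n-BuLi, THF, −78 °C) and formylated with DMF to 4-methoxy-3-[(triisopropylsilyl)oxy]benzaldehyde F1. Iridium-catalysed transfer-hydrogenative anti-(hydroxymethyl)allylation with commercial 4-vinyl-1,3-dioxolan-2-one ([IrCl(C8H12)]2 with C8H12 = 1,5-cyclooctadiene, (S)-5,5′-bis(diphenylphosphino)-4,4′-bi-1,3-benzodioxole, 4-cyano-3-nitrobenzoic acid, K3PO4, i-PrOH, THF, 70 °C) sets both carbinol-side stereocentres and gives (1S,2R)-2-ethenyl-1-{4-methoxy-3-[(triisopropylsilyl)oxy]phenyl}propane-1,3-diol F2. TBSCl/imidazole silylates the primary alcohol to the mono-TBS ether F3. I2, NaHCO3, MeCN closes the oxolane by 5-endo iodoetherification to the 4-iodo-oxolane F4 (C-4 epimers, both usable). A second portion of 6 is carboxylated (n-BuLi; CO2) to 4-methoxy-3-[(triisopropylsilyl)oxy]benzoic acid F5 and converted with (COCl)2/cat. DMF into the acid chloride F6. Nickel-catalysed reductive acyl cross-electrophile coupling of F4 with F6 (NiCl2(MeOCH2CH2OMe), 4,4′-di-tert-butyl-2,2′-bipyridine, Mn, DMA, rt) goes through the C-4 radical, places the aroyl group trans to the C-3 arm and gives the fully silylated trans ketone F7. n-Bu4NF/AcOH then gives 21.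

Step 10. The risk is double addition of the aryllithium or enolisation of the lactone. The fallback sets out from 17 and comes back at 19. Compound 17 is opened with MeNH(OMe)·HCl/i-PrMgCl (THF, −20 °C) to the cis hydroxy Weinreb amide F8. F8 is used crude with 2.2 equiv of 18 at −78 °C, the first equivalent deprotonating the alcohol. The N-methoxy-N-methyl amide gives a chelated tetrahedral intermediate that cannot over-add and releases 19 on work-up.

Step 11. The cis isomer may sit as its bicyclic lactol and resist equilibration to the trans ketone. The fallback sets out from 19 and comes back at 21. TESCl, imidazole, DMF traps the open keto form as the cis triethylsilyl ether F9, which cannot close to a lactol. 1,8-Diazabicyclo[5.4.0]undec-7-ene in toluene (60 °C) then epimerises C-4 to the trans triethylsilyl ether F10. n-Bu4NF/AcOH removes all three silyl groups to give 21.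

**Further compounds**
F1 | step 9 | 4-methoxy-3-[(triisopropylsilyl)oxy]benzaldehyde | COc1ccc(C=O)cc1O[Si](C(C)C)(C(C)C)C(C)C
F2 | step 9 | (1S,2R)-2-ethenyl-1-{4-methoxy-3-[(triisopropylsilyl)oxy]phenyl}propane-1,3-diol | O[C@H](c1ccc(OC)c(O[Si](C(C)C)(C(C)C)C(C)C)c1)[C@@H](CO)C=C
F3 | step 9 | (1S,2R)-2-({[tert-butyl(dimethyl)silyl]oxy}methyl)-1-{4-methoxy-3-[(triisopropylsilyl)oxy]phenyl}but-3-en-1-ol | O[C@H](c1ccc(OC)c(O[Si](C(C)C)(C(C)C)C(C)C)c1)[C@@H](CO[Si](C)(C)C(C)(C)C)C=C
F4 | step 9 | tert-butyl{[(2S,3R)-4-iodo-2-{4-methoxy-3-[(triisopropylsilyl)oxy]phenyl}oxolan-3-yl]methoxy}dimethylsilane (C-4 epimers) | IC1CO[C@H](c2ccc(OC)c(O[Si](C(C)C)(C(C)C)C(C)C)c2)[C@H]1CO[Si](C)(C)C(C)(C)C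
F5 | step 9 | 4-methoxy-3-[(triisopropylsilyl)oxy]benzoic acid | COc1ccc(C(=O)O)cc1O[Si](C(C)C)(C(C)C)C(C)C
F6 | step 9 | 4-methoxy-3-[(triisopropylsilyl)oxy]benzoyl chloride | COc1ccc(C(Cl)=O)cc1O[Si](C(C)C)(C(C)C)C(C)C
F7 | step 9 | [(3S,4R,5S)-4-({[tert-butyl(dimethyl)silyl]oxy}methyl)-5-{4-methoxy-3-[(triisopropylsilyl)oxy]phenyl}oxolan-3-yl]{4-methoxy-3-[(triisopropylsilyl)oxy]phenyl}methanone | COc1ccc(C(=O)[C@@H]2CO[C@H](c3ccc(OC)c(O[Si](C(C)C)(C(C)C)C(C)C)c3)[C@H]2CO[Si](C)(C)C(C)(C)C)cc1O[Si](C(C)C)(C(C)C)C(C)C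
F8 | step 10 | (3R,4R,5S)-4-(hydroxymethyl)-N-methoxy-N-methyl-5-{4-methoxy-3-[(triisopropylsilyl)oxy]phenyl}oxolane-3-carboxamide | CON(C)C(=O)[C@H]1CO[C@H](c2ccc(OC)c(O[Si](C(C)C)(C(C)C)C(C)C)c2)[C@H]1CO
F9 | step 11 | [(3R,4R,5S)-5-{4-methoxy-3-[(triisopropylsilyl)oxy]phenyl}-4-{[(triethylsilyl)oxy]methyl}oxolan-3-yl]{4-methoxy-3-[(triisopropylsilyl)oxy]phenyl}methanone | COc1ccc(C(=O)[C@H]2CO[C@H](c3ccc(OC)c(O[Si](C(C)C)(C(C)C)C(C)C)c3)[C@H]2CO[Si](CC)(CC)CC)cc1O[Si](C(C)C)(C(C)C)C(C)C
F10 | step 11 | [(3S,4R,5S)-5-{4-methoxy-3-[(triisopropylsilyl)oxy]phenyl}-4-{[(triethylsilyl)oxy]methyl}oxolan-3-yl]{4-methoxy-3-[(triisopropylsilyl)oxy]phenyl}methanone | COc1ccc(C(=O)[C@@H]2CO[C@H](c3ccc(OC)c(O[Si](C(C)C)(C(C)C)C(C)C)c3)[C@H]2CO[Si](CC)(CC)CC)cc1O[Si](C(C)C)(C(C)C)C(C)C
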